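**Assumption:** the target SMILES contains no stereocenters, so glicophenone as written is achiral and there is no configuration to set.

## Retrosynthetic overview
1. Glicophenone (**15**) comes from global desilylation of the bis-TIPS ether **14**.
2. **14** comes from Lewis-acid C-prenylation of the one remaining position flanking the OMe in **12**.
3. The key Ar–CH2 bond of **12** forms by radical C–H phenacylation. The phenacyl radical from 2-chloro-1-(2,4-dihydroxyphenyl)ethanone (**11**) adds to 1-methoxy-3,5-bis(TIPSO)benzene (**9**).
4. Both benzene rings come from resorcinol, so no rings are formed. Ring B is made by C-acylation. Ring A gets its third meta oxygen by Ir-catalysed C5–H borylation, oxidation and methylation.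

## Route

**Step 1**
Reactants: 1 (resorcinol), 2 (triisopropylsilyl chloride, 2.2 equiv)
Product: 3 (1,3-bis(triisopropylsilyloxy)benzene)
Conditions: imidazole (2.5 equiv), DMF, rt, 12 h
Reagents that add atoms: TIPSCl, `CC(C)[Si](Cl)(C(C)C)C(C)C` (two TIPS groups)
Why: O-silylation of both phenols gives bulky, base-stable and Oxone-stable protecting groups that also make the later borylation sterically controlled.

**Step 2**
Reactants: 3, 4 (B2pin2)
Product: 5 (2-[3,5-bis(TIPSO)phenyl]-Bpin)
Conditions: [Ir(cod)OMe]2 (1.5 mol%), dtbpy (3 mol%), B2pin2 (0.6 equiv), THF, 80 °C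
Reagents that add atoms: B2pin2, `CC1(C)OB(OC1(C)C)B1OC(C)(C)C(C)(C)O1` (Bpin group)
Why: Ir-catalysed C–H borylation is governed by sterics. In a 1,3-disubstituted arene it goes to C5, meta to both silyloxy groups, which marks the position of the third oxygen.

**Step 3**
Reactants: 5, 6 (Oxone)
Product: 7 (3,5-bis(TIPSO)phenol)
Conditions: Oxone, acetone/H2O 1:1, rt, 15 min
Reagents that add atoms: Oxone (KHSO5), `[K+].OOS([O-])(=O)=O` (supplies the phenolic O)
Why: Oxone oxidises the aryl C–B bond to C–O (ipso-hydroxylation of an arylboronate) in minutes at rt, and aryl TIPS ethers tolerate these conditions.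

**Step 4**
Reactants: 7, 8 (MeI)
Product: 9 (1-methoxy-3,5-bis(TIPSO)benzene)
Conditions: K2CO3, acetone, 50 °C, 6 h (sealed vessel)
Reagents that add atoms: MeI, `CI` (OCH3)
Why: Williamson O-methylation (SN2) of the only free phenol sets the C-OMe that will sit between the two positions to be substituted.

**Step 5**
Reactants: 1 (resorcinol), 10 (chloroacetyl chloride)
Product: 11 (2-chloro-1-(2,4-dihydroxyphenyl)ethanone)
Conditions: AlCl3 (3 equiv), PhNO2, 0 °C to rt, 8 h
Reagents that add atoms: ClCH2COCl, `ClCC(Cl)=O` (ClCH2C(=O) group)
Why: Friedel–Crafts C-acylation occurs para to one OH and ortho to the other, and the product is stabilised as the chelated 2-hydroxyaryl ketone. This gives the ring-B ketone that carries the α-chloro radical precursor.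

**Step 6 (key radical step)**
Reactants: 9 (3 equiv), 11 (1 equiv)
Product: 12 (1-(2,4-dihydroxyphenyl)-2-[2-methoxy-4,6-bis(TIPSO)phenyl]ethanone)
Conditions: fac-Ir(ppy)3 (1 mol%), 2,6-lutidine (1.5 equiv), NaI (20 mol%), MeCN (0.1 M), blue LEDs (455 nm), 25 °C, 24 h
Reagents that add atoms: none
Why: Proposed new method: photoexcited Ir(III)* reduces the α-halo ketone (chloride exchanged in situ for iodide by NaI) to the electrophilic phenacyl radical. This radical adds to the electron-rich arene at C2 (between OMe and OTIPS) in a homolytic aromatic substitution. The cyclohexadienyl radical is oxidised by Ir(IV) and loses H+ to lutidine. Excess arene suppresses double alkylation, and the crowded C4 site between the two OTIPS groups is disfavoured. The closest known reaction is photoredox radical C–H alkylation of electron-rich arenes with α-bromo carbonyl compounds. No stereocenter forms.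

**Step 7**
Reactants: 12, 13 (prenol, 3-methylbut-2-en-1-ol)
Product: 14 (1-(2,4-dihydroxyphenyl)-2-[3-methyl-but-2-enyl-substituted 2-methoxy-4,6-bis(TIPSO)phenyl]ethanone; prenylated bis-TIPS deoxybenzoin)
Conditions: Ca(NTf2)2 (5 mol%), nBu4NPF6 (5 mol%), CH2Cl2, 25 °C, 12 h
Reagents that add atoms: prenol, `CC(C)=CCO` (prenyl group; OH leaves as water)
Why: Lewis-acid-catalysed Friedel–Crafts allylation with the prenyl cation equivalent goes to the most nucleophilic arene, the trioxygenated ring A. It takes the free position beside the small OMe (C6) rather than the position between two OTIPS groups, and ring B is comparatively deactivated by the chelated acyl group. The prenyl group goes on after the radical step so that the alkene is not exposed to the electrophilic phenacyl radical. No stereocenter forms.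

**Step 8**
Reactants: 14
Product: 15 (glicophenone)
Conditions: TBAF (4 equiv), AcOH (4 equiv), THF, 0 °C to rt, 2 h, under Ar
Reagents that add atoms: none
Why: Fluoride-mediated Si–O cleavage releases both ring-A phenols. AcOH buffering and argon limit enolate autoxidation of the deoxybenzoin CH2, and the prenyl alkene, OMe and ketone are untouched.

**Check:** The atoms follow through steps 1–8, and the final product is `COc1c(CC=C(C)C)c(O)cc(O)c1CC(=O)c1ccc(O)cc1O`. Ring A has OMe flanked by prenyl and CH2CO, OH at both outer oxygens, and H between them. Ring B is a 2,4-dihydroxyphenyl ketone. There are no stereocenters to be set or scrambled.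

## Compound list
1 | resorcinol | `Oc1cccc(O)c1` | starting material
2 | triisopropylsilyl chloride | `CC(C)[Si](Cl)(C(C)C)C(C)C` | starting material
3 | 1,3-bis(triisopropylsilyloxy)benzene | `CC(C)[Si](C(C)C)(C(C)C)Oc1cccc(O[Si](C(C)C)(C(C)C)C(C)C)c1` | intermediate
4 | bis(pinacolato)diboron | `CC1(C)OB(OC1(C)C)B1OC(C)(C)C(C)(C)O1` | starting material
5 | 3,5-bis(TIPSO)phenyl-Bpin | `CC(C)[Si](C(C)C)(C(C)C)Oc1cc(O[Si](C(C)C)(C(C)C)C(C)C)cc(c1)B1OC(C)(C)C(C)(C)O1` | intermediate
6 | Oxone (potassium peroxymonosulfate) | `[K+].OOS([O-])(=O)=O` | starting material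
7 | 3,5-bis(TIPSO)phenol | `CC(C)[Si](C(C)C)(C(C)C)Oc1cc(O)cc(O[Si](C(C)C)(C(C)C)C(C)C)c1` | intermediate
8 | iodomethane | `CI` | starting material
9 | 1-methoxy-3,5-bis(TIPSO)benzene | `COc1cc(O[Si](C(C)C)(C(C)C)C(C)C)cc(O[Si](C(C)C)(C(C)C)C(C)C)c1` | intermediate
10 | chloroacetyl chloride | `ClCC(Cl)=O` | starting material
11 | 2-chloro-1-(2,4-dihydroxyphenyl)ethanone | `O=C(CCl)c1ccc(O)cc1O` | intermediate
12 | 1-(2,4-dihydroxyphenyl)-2-[2-methoxy-4,6-bis(TIPSO)phenyl]ethanone | `COc1cc(O[Si](C(C)C)(C(C)C)C(C)C)cc(O[Si](C(C)C)(C(C)C)C(C)C)c1CC(=O)c1ccc(O)cc1O` | intermediate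
13 | 3-methylbut-2-en-1-ol (prenol) | `CC(C)=CCO` | starting material
14 | 1-(2,4-dihydroxyphenyl)-2-[3-prenyl-2-methoxy-4,6-bis(TIPSO)phenyl]ethanone | `COc1c(CC=C(C)C)c(O[Si](C(C)C)(C(C)C)C(C)C)cc(O[Si](C(C)C)(C(C)C)C(C)C)c1CC(=O)c1ccc(O)cc1O` | intermediate
15 | glicophenone | `COc1c(CC=C(C)C)c(O)cc(O)c1CC(=O)c1ccc(O)cc1O` | target

## Totals
Total steps: 8. Longest linear sequence: 7 (steps 1, 2, 3, 4, 6, 7, 8; step 5 is a parallel branch that makes **11**).

## Three steps most likely to fail
1. **Step 6, radical C–H phenacylation.** Risks are low conversion on the hindered arene, dialkylation, and interference from the free ring-B phenols (for example quenching of the radical or O-alkylation).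
   - Fallback: use a polar, radical-free coupling. Monobrominate **9** with NBS (1 equiv; separate the C2 and C4 isomers), then run a Pd-catalysed α-arylation of 2',4'-bis(MOMO)acetophenone, and remove the MOM groups in the final step.
2. **Step 7, Friedel–Crafts prenylation.** Risks are TIPS lability, over-alkylation, prenyl-cation cyclisation or O-prenylation, and attack at the hindered site between the two OTIPS groups or on ring B.
   - Fallback: brominate the free ring-A position of **12** with NBS, then run a Pd-catalysed Negishi coupling with prenylzinc bromide to install the linear prenyl group.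
3. **Step 8, global desilylation.** Risks are base-mediated air oxidation of the doubly activated CH2 and decomposition of the polyphenol.
   - Fallback: use MOM ethers instead of TIPS ethers from step 1 onward. Bis-MOM-resorcinol borylates at C5 in the same way. Accept a separable C2/C4 regioisomer mixture in the radical step, then remove the MOM groups with HCl/MeOH, which avoids fluoride and base entirely.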